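The synthesis rests on disconnecting the side chain between the oxirane CH carbon (C15) and the methyl-bearing carbon C16. The oxirane is treated as a masked E-trisubstituted C14=C15 alkene whose C14 methyl and C15 substituent are cis, the signature of a syn methylmetalation of a terminal alkyne. In one flask, a C11–C15 alkyne is carboaluminated and the derived alkenyl alanate opens a C16–C19 trans-epoxide at C16 with inversion. This creates the C14 methyl, the alkene geometry, the C15–C16 bond, the C16 stereocentre and a free C17 hydroxyl for methylation. A Julia–Kocienski olefination then attaches the oxane fragment and a hydroxyl-directed epoxidation finishes.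

Key step: step 13

Remark: atoms are numbered C1 (carboxyl carbon) to C19 (terminal methyl) along the chain, the oxane holds C3–C7 and the oxirane C14–C15; the acid is carried as its ethyl ester until step 20.

Step 1
Reactants: 1 2,2-dimethoxyacetaldehyde; 2 2-(triphenylphosphoranylidene)propanal
Product: 3 (2E)-4,4-dimethoxy-2-methylbut-2-enal
Conditions: CH2Cl2, rt (1 extracted from its aqueous solution into CH2Cl2)
Reagents that add atoms: none
Why: Wittig olefination with the stabilised formyl ylide should attack the non-conjugated aldehyde of 1 and give the E-enal.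

Step 2
Reactants: 3 (2E)-4,4-dimethoxy-2-methylbut-2-enal
Product: 4 (2E,4S,5S)-1,1-dimethoxy-3,5-dimethylhepta-2,6-dien-4-ol
Conditions: trans-2-butene, KOtBu, n-BuLi, THF, −78 to −45 °C; (−)-Ipc2BOMe [from (+)-α-pinene], −78 °C; BF3·OEt2; then 3, −78 °C; NaOH, H2O2, rt
Reagents that add atoms: trans-2-butene, C/C=C/C
Why: Brown crotylboration through a closed chair transition state, in which the E-crotyl geometry should give the 4,5-anti pair and the isopinocampheyl groups should direct attack to the si face of the aldehyde, setting 4S (C7) and 5S (C6).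

Step 3
Reactants: 4 (2E,4S,5S)-1,1-dimethoxy-3,5-dimethylhepta-2,6-dien-4-ol; 5 ethyl (2Z)-3-iodoprop-2-enoate
Product: 7 ethyl (2Z,6S,7S,8E)-7-hydroxy-10,10-dimethoxy-6,8-dimethyldeca-2,8-dienoate, via alkylborane 6 (not isolated)
Conditions: 9-BBN dimer (excess), THF, 0 °C to rt; then 5, PdCl2(dppf) (5 mol%), AsPh3, Cs2CO3, DMF/H2O, rt
Reagents that add atoms: none
Why: 9-BBN should hydroborate only the monosubstituted alkene at its terminus, and the B-alkyl Suzuki–Miyaura coupling with the vinyl iodide then adds C1–C3 without touching the stereocentres.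

Step 4
Reactants: 7 ethyl (2Z,6S,7S,8E)-7-hydroxy-10,10-dimethoxy-6,8-dimethyldeca-2,8-dienoate
Product: 8 ethyl 2-[(2R,5S,6S)-6-[(2E)-4,4-dimethoxybut-2-en-2-yl]-5-methyloxan-2-yl]acetate
Conditions: KOtBu (0.2 equiv), THF, 0 °C to rt
Reagents that add atoms: none
Why: Intramolecular oxa-Michael addition (6-exo-trig) under equilibrating conditions should give the all-equatorial 2,6-cis oxane, so that C3 (R) is set by thermodynamic control from C6 and C7.

Step 5
Reactants: 8 ethyl 2-[(2R,5S,6S)-6-[(2E)-4,4-dimethoxybut-2-en-2-yl]-5-methyloxan-2-yl]acetate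
Product: 9 ethyl 2-[(2R,5S,6S)-5-methyl-6-[(2E)-4-oxobut-2-en-2-yl]oxan-2-yl]acetate
Conditions: p-TsOH·H2O (cat.), acetone/H2O, rt
Reagents that add atoms: water, O
Why: Acid-catalysed hydrolysis of the allylic dimethyl acetal should release the conjugated E-enal while the oxane and the ester stay intact.

Step 6
Reactants: 10 (4R)-4-benzyl-3-propanoyl-1,3-oxazolidin-2-one; 11 3-bromoprop-1-yne
Product: 12 (4R)-4-benzyl-3-[(2S)-2-methylpent-4-ynoyl]-1,3-oxazolidin-2-one
Conditions: NaHMDS, THF, −78 °C; then 11, −78 to −40 °C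
Reagents that add atoms: none
Why: Evans alkylation, in which the chelated Z sodium enolate is alkylated on the face opposite to the benzyl group, setting C12 (S).

Step 7
Reactants: 12 (4R)-4-benzyl-3-[(2S)-2-methylpent-4-ynoyl]-1,3-oxazolidin-2-one
Product: 13 (2S)-2-methylpent-4-yn-1-ol
Conditions: LiBH4, MeOH (1 equiv), Et2O, 0 °C
Reagents that add atoms: none
Why: Reductive cleavage of the imide should give the primary alcohol without epimerisation and return the auxiliary.

Step 8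
Reactants: 13 (2S)-2-methylpent-4-yn-1-ol
Product: 14 tert-butyldimethyl{[(2S)-2-methylpent-4-yn-1-yl]oxy}silane
Conditions: TBSCl, imidazole, CH2Cl2, rt
Reagents that add atoms: tert-butyldimethylsilyl chloride, CC(C)(C)[Si](C)(C)Cl
Why: Standard silylation gives an ether that is inert to organoaluminium and organolithium reagents.

Step 9
Reactants: 15 rac-(3E)-pent-3-en-2-ol
Product: 16 (1S)-1-[(2S,3S)-3-methyloxiran-2-yl]ethan-1-ol
Conditions: Ti(OiPr)4 (0.1 equiv), L-(+)-diisopropyl tartrate (0.15 equiv), t-BuOOH (0.45 equiv), 4 Å MS, CH2Cl2, −20 °C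
Reagents that add atoms: tert-butyl hydroperoxide, CC(C)(C)OO
Why: Sharpless kinetic resolution, in which the L-(+)-tartrate catalyst should epoxidise the (S)-alcohol fast to the erythro (2S,3S)-oxirane, setting C16 and C17, and leave the (R)-alcohol behind.

Step 10
Reactants: 16 (1S)-1-[(2S,3S)-3-methyloxiran-2-yl]ethan-1-ol
Product: 17 (1R)-1-[(2R,3S)-3-methyloxiran-2-yl]ethyl 4-nitrobenzoate
Conditions: 4-nitrobenzoic acid, PPh3, DIAD, THF, 0 °C to rt
Reagents that add atoms: 4-nitrobenzoic acid, O=C(O)c1ccc(cc1)[N+](=O)[O-]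
Why: Mitsunobu esterification inverts the carbinol carbon (C18) by SN2 displacement, turning the erythro into the required threo arrangement (the oxirane descriptor changes only by priority).

Step 11
Reactants: 17 (1R)-1-[(2R,3S)-3-methyloxiran-2-yl]ethyl 4-nitrobenzoate
Product: 18 (1R)-1-[(2S,3S)-3-methyloxiran-2-yl]ethan-1-ol
Conditions: K2CO3 (0.2 equiv), MeOH, 0 °C
Reagents that add atoms: none
Why: Transesterification of the activated ester under weakly basic, cold conditions should free the alcohol before epoxide migration can set in.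

Step 12
Reactants: 18 (1R)-1-[(2S,3S)-3-methyloxiran-2-yl]ethan-1-ol
Product: 19 tert-butyldimethyl{(1R)-1-[(2R,3S)-3-methyloxiran-2-yl]ethoxy}silane
Conditions: TBSCl, imidazole, DMF, 0 °C to rt
Reagents that add atoms: tert-butyldimethylsilyl chloride, CC(C)(C)[Si](C)(C)Cl
Why: Silylation protects O18 with a bulky, non-chelating group that also shields C17 in the next step.

Step 13
Reactants: 14 tert-butyldimethyl{[(2S)-2-methylpent-4-yn-1-yl]oxy}silane; 19 tert-butyldimethyl{(1R)-1-[(2R,3S)-3-methyloxiran-2-yl]ethoxy}silane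
Product: 22 (2R,3R,4S,5E,8S)-2,9-bis[(tert-butyldimethylsilyl)oxy]-4,6,8-trimethylnon-5-en-3-ol, via alkenylalane 20 (not isolated), via lithium alanate 21 (not isolated)
Conditions: 14 (1.3 equiv), Me3Al (2.6 equiv), Cp2ZrCl2 (0.3 equiv), CH2Cl2, 0 °C to rt; volatiles removed under vacuum; hexane/Et2O, n-BuLi (1.3 equiv), −78 to 0 °C; 19 (1.0 equiv), 0 °C to rt; aqueous Rochelle salt
Reagents that add atoms: trimethylaluminium, C[Al](C)C
Why: Zirconium-catalysed syn carboalumination (Negishi) places methyl on the internal carbon (C14) and aluminium on the terminal carbon (C15) of 14, so the E geometry of C14=C15 follows from the syn addition. n-BuLi converts alane 20 into the nucleophilic alanate 21, which should transfer its alkenyl group in preference to methyl or butyl and open 19 by SN2 attack; the closest known reaction type is the opening of epoxides by alkenyl alanates from carboalumination. No ring is closed. The new stereocentre C16 is controlled by the oxirane: backside attack inverts C16 and leaves C17 untouched, which gives the syn C16-methyl/C17-oxygen pattern. The step needs attack at C16 and not at C17; the substrate secures this because C17 carries the branched, inductively deactivating silyloxyethyl group whereas C16 carries only a methyl. The opening frees the C17 hydroxyl alone, so O17 and O18 are told apart without further steps.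

Step 14
Reactants: 22 (2R,3R,4S,5E,8S)-2,9-bis[(tert-butyldimethylsilyl)oxy]-4,6,8-trimethylnon-5-en-3-ol
Product: 23 (2R,3R,4S,5E,8S)-2,9-bis[(tert-butyldimethylsilyl)oxy]-3-methoxy-4,6,8-trimethylnon-5-ene
Conditions: Me3OBF4, 1,8-bis(dimethylamino)naphthalene, 4 Å MS, CH2Cl2, rt
Reagents that add atoms: trimethyloxonium tetrafluoroborate, C[O+](C)C.F[B-](F)(F)F
Why: O-Methylation with the Meerwein salt and a non-nucleophilic base avoids a free alkoxide and thus 1,2-silyl migration from O18 to O17.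

Step 15
Reactants: 23 (2R,3R,4S,5E,8S)-2,9-bis[(tert-butyldimethylsilyl)oxy]-3-methoxy-4,6,8-trimethylnon-5-ene
Product: 24 (2S,4E,6S,7R,8R)-8-[(tert-butyldimethylsilyl)oxy]-7-methoxy-2,4,6-trimethylnon-4-en-1-ol
Conditions: HF·pyridine, pyridine, THF, 0 °C
Reagents that add atoms: none
Why: Under buffered HF·pyridine the primary silyl ether should be cleaved much faster than the hindered secondary one at C18.

Step 16
Reactants: 24 (2S,4E,6S,7R,8R)-8-[(tert-butyldimethylsilyl)oxy]-7-methoxy-2,4,6-trimethylnon-4-en-1-ol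
Product: 25 5-{[(2S,4E,6S,7R,8R)-8-[(tert-butyldimethylsilyl)oxy]-7-methoxy-2,4,6-trimethylnon-4-en-1-yl]sulfanyl}-1-phenyl-1H-tetrazole
Conditions: 1-phenyl-1H-tetrazole-5-thiol, PPh3, DIAD, THF, 0 °C to rt
Reagents that add atoms: 1-phenyl-1H-tetrazole-5-thiol, Sc1nnnn1-c1ccccc1
Why: Mitsunobu thioetherification of the primary alcohol installs the heteroaryl sulfide at C11.

Step 17
Reactants: 25 5-{[(2S,4E,6S,7R,8R)-8-[(tert-butyldimethylsilyl)oxy]-7-methoxy-2,4,6-trimethylnon-4-en-1-yl]sulfanyl}-1-phenyl-1H-tetrazole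
Product: 26 5-{[(2S,4E,6S,7R,8R)-8-[(tert-butyldimethylsilyl)oxy]-7-methoxy-2,4,6-trimethylnon-4-en-1-yl]sulfonyl}-1-phenyl-1H-tetrazole
Conditions: (NH4)6Mo7O24·4H2O (0.2 equiv), 30% H2O2, EtOH, 0 °C to rt
Reagents that add atoms: hydrogen peroxide, OO
Why: Molybdate-catalysed peroxide oxidation takes the sulfide to the sulfone, and the isolated trisubstituted alkene, which has no free hydroxyl nearby, should not be epoxidised.

Step 18
Reactants: 26 5-{[(2S,4E,6S,7R,8R)-8-[(tert-butyldimethylsilyl)oxy]-7-methoxy-2,4,6-trimethylnon-4-en-1-yl]sulfonyl}-1-phenyl-1H-tetrazole; 9 ethyl 2-[(2R,5S,6S)-5-methyl-6-[(2E)-4-oxobut-2-en-2-yl]oxan-2-yl]acetate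
Product: 27 ethyl 2-[(2R,5S,6S)-6-[(2E,4E,6S,8E,10S,11R,12R)-12-[(tert-butyldimethylsilyl)oxy]-11-methoxy-6,8,10-trimethyltrideca-2,4,8-trien-2-yl]-5-methyloxan-2-yl]acetate
Conditions: 26, KHMDS (1.05 equiv), DME, −60 °C; then 9, −60 °C to rt
Reagents that add atoms: none
Why: Julia–Kocienski olefination (addition, Smiles rearrangement, elimination), which with an α-branched phenyltetrazolyl sulfone and a potassium counter-ion in DME should give the E-C10=C11 alkene of the diene.

Step 19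
Reactants: 27 ethyl 2-[(2R,5S,6S)-6-[(2E,4E,6S,8E,10S,11R,12R)-12-[(tert-butyldimethylsilyl)oxy]-11-methoxy-6,8,10-trimethyltrideca-2,4,8-trien-2-yl]-5-methyloxan-2-yl]acetate
Product: 28 ethyl 2-[(2R,5S,6S)-6-[(2E,4E,6S,8E,10S,11R,12R)-12-hydroxy-11-methoxy-6,8,10-trimethyltrideca-2,4,8-trien-2-yl]-5-methyloxan-2-yl]acetate
Conditions: HF·pyridine, THF, 0 °C to rt
Reagents that add atoms: none
Why: Fluoride cleaves the remaining secondary silyl ether while the diene, the ester and the methyl ether are inert.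

Step 20
Reactants: 28 ethyl 2-[(2R,5S,6S)-6-[(2E,4E,6S,8E,10S,11R,12R)-12-hydroxy-11-methoxy-6,8,10-trimethyltrideca-2,4,8-trien-2-yl]-5-methyloxan-2-yl]acetate
Product: 29 2-[(2R,5S,6S)-6-[(2E,4E,6S,8E,10S,11R,12R)-12-hydroxy-11-methoxy-6,8,10-trimethyltrideca-2,4,8-trien-2-yl]-5-methyloxan-2-yl]acetic acid
Conditions: LiOH, THF/MeOH/H2O, rt; then 0.5 M HCl to pH 4
Reagents that add atoms: lithium hydroxide, [Li+].[OH-]
Why: Saponification of the ethyl ester, which does not endanger C3 because the 2,6-cis oxane is the thermodynamically preferred isomer.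

Step 21
Reactants: 29 2-[(2R,5S,6S)-6-[(2E,4E,6S,8E,10S,11R,12R)-12-hydroxy-11-methoxy-6,8,10-trimethyltrideca-2,4,8-trien-2-yl]-5-methyloxan-2-yl]acetic acid
Product: 30 herboxidiene
Conditions: VO(acac)2 (0.1 equiv), t-BuOOH (in decane), CH2Cl2, −15 °C
Reagents that add atoms: tert-butyl hydroperoxide, CC(C)(C)OO
Why: Hydroxyl-directed epoxidation, in which the C18 hydroxyl binds vanadium and delivers oxygen only to the nearby C14=C15 alkene, whose conformation is fixed by allylic 1,3-strain between the C14 methyl and the C16 substituents and should expose the face giving the (14R,15R)-oxirane, while the remote diene is left alone.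

Compound list
1 | 2,2-dimethoxyacetaldehyde | COC(OC)C=O | starting material
2 | 2-(triphenylphosphoranylidene)propanal | CC(C=O)=P(c1ccccc1)(c1ccccc1)c1ccccc1 | starting material
3 | (2E)-4,4-dimethoxy-2-methylbut-2-enal | COC(OC)/C=C(\C)C=O | intermediate
4 | (2E,4S,5S)-1,1-dimethoxy-3,5-dimethylhepta-2,6-dien-4-ol | COC(OC)/C=C(\C)[C@@H](O)[C@@H](C)C=C | intermediate
5 | ethyl (2Z)-3-iodoprop-2-enoate | CCOC(=O)/C=C\I | starting material
6 | (2E,4S,5S)-7-(9-borabicyclo[3.3.1]nonan-9-yl)-1,1-dimethoxy-3,5-dimethylhept-2-en-4-ol (not isolated) | COC(OC)/C=C(\C)[C@@H](O)[C@@H](C)CCB1C2CCCC1CCC2 | intermediate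
7 | ethyl (2Z,6S,7S,8E)-7-hydroxy-10,10-dimethoxy-6,8-dimethyldeca-2,8-dienoate | COC(OC)/C=C(\C)[C@@H](O)[C@@H](C)CC/C=C\C(=O)OCC | intermediate
8 | ethyl 2-[(2R,5S,6S)-6-[(2E)-4,4-dimethoxybut-2-en-2-yl]-5-methyloxan-2-yl]acetate | COC(OC)/C=C(\C)[C@H]1O[C@@H](CC(=O)OCC)CC[C@@H]1C | intermediate
9 | ethyl 2-[(2R,5S,6S)-5-methyl-6-[(2E)-4-oxobut-2-en-2-yl]oxan-2-yl]acetate | O=C/C=C(\C)[C@H]1O[C@@H](CC(=O)OCC)CC[C@@H]1C | intermediate
10 | (4R)-4-benzyl-3-propanoyl-1,3-oxazolidin-2-one | CCC(=O)N1[C@H](Cc2ccccc2)COC1=O | starting material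
11 | 3-bromoprop-1-yne | C#CCBr | starting material
12 | (4R)-4-benzyl-3-[(2S)-2-methylpent-4-ynoyl]-1,3-oxazolidin-2-one | C#CC[C@H](C)C(=O)N1[C@H](Cc2ccccc2)COC1=O | intermediate
13 | (2S)-2-methylpent-4-yn-1-ol | C#CC[C@H](C)CO | intermediate
14 | tert-butyldimethyl{[(2S)-2-methylpent-4-yn-1-yl]oxy}silane | C#CC[C@H](C)CO[Si](C)(C)C(C)(C)C | intermediate
15 | rac-(3E)-pent-3-en-2-ol | C/C=C/C(C)O | starting material
16 | (1S)-1-[(2S,3S)-3-methyloxiran-2-yl]ethan-1-ol | C[C@@H]1O[C@H]1[C@H](C)O | intermediate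
17 | (1R)-1-[(2R,3S)-3-methyloxiran-2-yl]ethyl 4-nitrobenzoate | C[C@@H]1O[C@H]1[C@@H](C)OC(=O)c1ccc(cc1)[N+](=O)[O-] | intermediate
18 | (1R)-1-[(2S,3S)-3-methyloxiran-2-yl]ethan-1-ol | C[C@@H]1O[C@H]1[C@@H](C)O | intermediate
19 | tert-butyldimethyl{(1R)-1-[(2R,3S)-3-methyloxiran-2-yl]ethoxy}silane | C[C@@H]1O[C@H]1[C@@H](C)O[Si](C)(C)C(C)(C)C | intermediate
20 | [(1E,4S)-5-[(tert-butyldimethylsilyl)oxy]-2,4-dimethylpent-1-en-1-yl]dimethylalumane (not isolated) | C[Al](C)/C=C(\C)C[C@H](C)CO[Si](C)(C)C(C)(C)C | intermediate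
21 | lithium butyl[(1E,4S)-5-[(tert-butyldimethylsilyl)oxy]-2,4-dimethylpent-1-en-1-yl]dimethylaluminate (not isolated) | [Li+].CCCC[Al-](C)(C)/C=C(\C)C[C@H](C)CO[Si](C)(C)C(C)(C)C | intermediate
22 | (2R,3R,4S,5E,8S)-2,9-bis[(tert-butyldimethylsilyl)oxy]-4,6,8-trimethylnon-5-en-3-ol | O[C@H]([C@@H](C)/C=C(\C)C[C@H](C)CO[Si](C)(C)C(C)(C)C)[C@@H](C)O[Si](C)(C)C(C)(C)C | intermediate
23 | (2R,3R,4S,5E,8S)-2,9-bis[(tert-butyldimethylsilyl)oxy]-3-methoxy-4,6,8-trimethylnon-5-ene | CO[C@H]([C@@H](C)/C=C(\C)C[C@H](C)CO[Si](C)(C)C(C)(C)C)[C@@H](C)O[Si](C)(C)C(C)(C)C | intermediate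
24 | (2S,4E,6S,7R,8R)-8-[(tert-butyldimethylsilyl)oxy]-7-methoxy-2,4,6-trimethylnon-4-en-1-ol | CO[C@H]([C@@H](C)/C=C(\C)C[C@H](C)CO)[C@@H](C)O[Si](C)(C)C(C)(C)C | intermediate
25 | 5-{[(2S,4E,6S,7R,8R)-8-[(tert-butyldimethylsilyl)oxy]-7-methoxy-2,4,6-trimethylnon-4-en-1-yl]sulfanyl}-1-phenyl-1H-tetrazole | CO[C@H]([C@@H](C)/C=C(\C)C[C@H](C)CSc1nnnn1-c1ccccc1)[C@@H](C)O[Si](C)(C)C(C)(C)C | intermediate
26 | 5-{[(2S,4E,6S,7R,8R)-8-[(tert-butyldimethylsilyl)oxy]-7-methoxy-2,4,6-trimethylnon-4-en-1-yl]sulfonyl}-1-phenyl-1H-tetrazole | CO[C@H]([C@@H](C)/C=C(\C)C[C@H](C)CS(=O)(=O)c1nnnn1-c1ccccc1)[C@@H](C)O[Si](C)(C)C(C)(C)C | intermediate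
27 | ethyl 2-[(2R,5S,6S)-6-[(2E,4E,6S,8E,10S,11R,12R)-12-[(tert-butyldimethylsilyl)oxy]-11-methoxy-6,8,10-trimethyltrideca-2,4,8-trien-2-yl]-5-methyloxan-2-yl]acetate | CO[C@H]([C@@H](C)/C=C(\C)C[C@H](C)/C=C/C=C(\C)[C@H]1O[C@@H](CC(=O)OCC)CC[C@@H]1C)[C@@H](C)O[Si](C)(C)C(C)(C)C | intermediate
28 | ethyl 2-[(2R,5S,6S)-6-[(2E,4E,6S,8E,10S,11R,12R)-12-hydroxy-11-methoxy-6,8,10-trimethyltrideca-2,4,8-trien-2-yl]-5-methyloxan-2-yl]acetate | CO[C@H]([C@@H](C)/C=C(\C)C[C@H](C)/C=C/C=C(\C)[C@H]1O[C@@H](CC(=O)OCC)CC[C@@H]1C)[C@@H](C)O | intermediate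
29 | 2-[(2R,5S,6S)-6-[(2E,4E,6S,8E,10S,11R,12R)-12-hydroxy-11-methoxy-6,8,10-trimethyltrideca-2,4,8-trien-2-yl]-5-methyloxan-2-yl]acetic acid | CO[C@H]([C@@H](C)/C=C(\C)C[C@H](C)/C=C/C=C(\C)[C@H]1O[C@@H](CC(=O)O)CC[C@@H]1C)[C@@H](C)O | intermediate
30 | herboxidiene, 2-[(2R,5S,6S)-6-[(2E,4E,6S)-7-[(2R,3R)-3-[(2R,3R,4R)-4-hydroxy-3-methoxypentan-2-yl]-2-methyloxiran-2-yl]-6-methylhepta-2,4-dien-2-yl]-5-methyloxan-2-yl]acetic acid | CO[C@H]([C@@H](C)[C@H]1O[C@]1(C)C[C@H](C)/C=C/C=C(\C)[C@H]1O[C@@H](CC(=O)O)CC[C@@H]1C)[C@@H](C)O | target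

Total step count: 21. Longest linear sequence: 13 steps (15 to 30, steps 9 to 21).

Steps most likely to fail

Step 13. Alkenyl transfer from the alanate may be slow on the 2,3-disubstituted oxirane, so that methyl or butyl transfer, attack at C17 or Lewis-acid-promoted rearrangement of the epoxide compete. The fallback sets out from 14 and comes back at 22. The carboalumination of 14 is run as before and the alane is quenched with I2 (THF, −30 °C) to give the vinyl iodide tert-butyl{[(2S,4E)-5-iodo-2,4-dimethylpent-4-en-1-yl]oxy}dimethylsilane F1. Iodine–lithium exchange (t-BuLi, Et2O, −78 °C) gives the alkenyllithium F2, which together with BF3·OEt2 at −78 °C should open 19 at C16 with inversion (boron-trifluoride-assisted organolithium opening of epoxides) to give 22.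

Step 3. The free C7 hydroxyl can tie up the borane as a cyclic borinate and slow transmetalation, so that protodeboronation or β-hydride elimination of the alkylpalladium species takes over. The fallback sets out from 4 and comes back at 8. Linear-selective hydroformylation of the terminal alkene (Rh(acac)(CO)2, BIPHEPHOS, CO/H2, toluene, 60 °C) gives, after spontaneous ring closure, the lactol (5S,6S)-6-[(2E)-4,4-dimethoxybut-2-en-2-yl]-5-methyloxan-2-ol F3. Wittig reaction of the lactol with ethyl (triphenylphosphoranylidene)acetate (toluene, 80 °C) gives ethyl (2E,6S,7S,8E)-7-hydroxy-10,10-dimethoxy-6,8-dimethyldeca-2,8-dienoate F4, which closes to 8 under the conditions of step 4.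

Step 18. E selectivity at C10=C11 may erode, or the base may deprotonate enal 9 at its γ-position and open its β-alkoxy ester by retro-oxa-Michael reaction. The fallback exchanges the roles of the partners; it sets out from 9 and 24 and comes back at 27. Luche reduction of 9 (NaBH4, CeCl3·7H2O, MeOH, 0 °C) gives the allylic alcohol ethyl 2-[(2R,5S,6S)-6-[(2E)-4-hydroxybut-2-en-2-yl]-5-methyloxan-2-yl]acetate F5. Mitsunobu reaction with 1-phenyl-1H-tetrazole-5-thiol gives the allylic sulfide F6, and oxidation with (NH4)6Mo7O24/H2O2 gives the allylic sulfone F7. Alcohol 24 is oxidised with Dess–Martin periodinane to (2S,4E,6S,7R,8R)-8-[(tert-butyldimethylsilyl)oxy]-7-methoxy-2,4,6-trimethylnon-4-enal F8. Metalation of F7 (KHMDS, DME, −78 °C) and addition of F8 should give 27.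

Further compounds
F1 | step 13 | tert-butyl{[(2S,4E)-5-iodo-2,4-dimethylpent-4-en-1-yl]oxy}dimethylsilane | I/C=C(\C)C[C@H](C)CO[Si](C)(C)C(C)(C)C
F2 | step 13 | [(1E,4S)-5-[(tert-butyldimethylsilyl)oxy]-2,4-dimethylpent-1-en-1-yl]lithium | [Li]/C=C(\C)C[C@H](C)CO[Si](C)(C)C(C)(C)C
F3 | step 3 | (5S,6S)-6-[(2E)-4,4-dimethoxybut-2-en-2-yl]-5-methyloxan-2-ol | COC(OC)/C=C(\C)[C@H]1OC(O)CC[C@@H]1C
F4 | step 3 | ethyl (2E,6S,7S,8E)-7-hydroxy-10,10-dimethoxy-6,8-dimethyldeca-2,8-dienoate | COC(OC)/C=C(\C)[C@@H](O)[C@@H](C)CC/C=C/C(=O)OCC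
F5 | step 18 | ethyl 2-[(2R,5S,6S)-6-[(2E)-4-hydroxybut-2-en-2-yl]-5-methyloxan-2-yl]acetate | OC/C=C(\C)[C@H]1O[C@@H](CC(=O)OCC)CC[C@@H]1C
F6 | step 18 | ethyl 2-[(2R,5S,6S)-5-methyl-6-[(2E)-4-[(1-phenyl-1H-tetrazol-5-yl)sulfanyl]but-2-en-2-yl]oxan-2-yl]acetate | c1ccccc1-n1nnnc1SC/C=C(\C)[C@H]1O[C@@H](CC(=O)OCC)CC[C@@H]1C
F7 | step 18 | ethyl 2-[(2R,5S,6S)-5-methyl-6-[(2E)-4-[(1-phenyl-1H-tetrazol-5-yl)sulfonyl]but-2-en-2-yl]oxan-2-yl]acetate | c1ccccc1-n1nnnc1S(=O)(=O)C/C=C(\C)[C@H]1O[C@@H](CC(=O)OCC)CC[C@@H]1C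
F8 | step 18 | (2S,4E,6S,7R,8R)-8-[(tert-butyldimethylsilyl)oxy]-7-methoxy-2,4,6-trimethylnon-4-enal | CO[C@H]([C@@H](C)/C=C(\C)C[C@H](C)C=O)[C@@H](C)O[Si](C)(C)C(C)(C)C
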